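Percent of the substrate charged is the unit in which the north-east and south runs agree at their first reading and part later, so we reckon in it and watch the molar amount beside it.

| setting | north-east | south | flask |
|---|---|---|---|
| substrate | 1.7 M | 2.6 M | 1.2 M |
| remark | run made earlier | run made earlier |  |
| time |  |  | 15 d |

- north-east (time / d: target / %, substrate / %): 0.417: 7.4, 17.3; 1.25: 18.4, 1.0; 3.00: 15.8, 0.1; 10.0: 1.0, 0
- south (time / d: target / %, substrate / %): 0.417: 7.3, 16.8; 1.25: 21.6, 0.5; 3.00: 29.6, 1.0; 10.0: 0.8, 0

(readings scatter by 0.5 percentage points)

- a reading or a percentage of target counts all its forms, free or not

1. when, up to 15 d, the flask holds most target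
2. the amount of target, in percent of the substrate charged, at that time
3. the first time at which target reaches 14%, in the same percent, in d

We want the tail rate, the first-order rate at which target falls once it merely follows its slower source, the rate-limiting step of the tail. From the north-east run's last two readings it is 0.394 /d, good to about 0.0714 /d.

A second way uses the early rise. In the north-east run substrate falls at 4.21 /d, and the first target reading of that run, with target's losses ignored, gives the source's rate as 0.336 /d, a floor that lies below the tail rate. The south tail gives 0.516 /d, but that run held 0.770 M of target at 3.00 d, against 0.269 M in the north-east run, so we set it aside as the one that cheats.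

Extrapolating the tail to zero time gives 51.6%. If a two-step chain holds, target's loss rate is 1.16 /d. By this chain target's gain and loss balance, with the substrate's lag added, at 1.65 d, and there we put the peak of our flask, at an estimated 19.5%. That is 0.234 M, below the 0.313 M read in the north-east run at 1.25 d. A straight line between the first two north-east readings puts the asked level at about 0.917 d, and that is our estimate for the flask.

The forecast, reasoning that “The loss is the same in molar terms, not in percent.”, gives 16% at 1.6 d and the level at 1 d, a lower peak than ours.

The flask gives 20.0% at 1.66 d, and the level at 0.764 d.

    substrate → intermediate A (k = 0.00290 /min)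
    intermediate A ⇌ intermediate B (K = 0.140, k = 5.60 × 10⁻⁵ /min)
    intermediate B → intermediate C (k = 4.30 × 10⁻⁴ /min)
    intermediate C → side product (k = 6.90 × 10⁻⁴ /min)
    intermediate B → target (k = 1.10 × 10⁻⁴ /min)
    intermediate A → target (k = 2.90 × 10⁻⁴ /min)
    intermediate C → decomposed reagent (k = 5.20 × 10⁻⁴ /min)
    crystals ⇌ target, rate k8*(cs8 - [target]) while solid is left; crystals form when [target] > cs8 (solubility = 0.320 M, k = 0.0300 /min)
    target → over-reaction product (k = 7.60 × 10⁻⁴ /min)

The half-life of dissolved target by its passing into over-reaction product alone, 0.63 d, is shorter than the 1.7 d of intermediate A by its passing into target alone. At the best time the flask still holds 51.1% as intermediate A against 20.0% as target. Carrying the flask's 10.8% at 4.00 d forward at the tail rate gives 2.72% at 7.50 d, against the 2.45% the flask holds then. The neighbour flask with 3.0 M, which peaks at 33.5%, holds 0.0876% at 15.0 d, against 0.139% from the tail.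

The earlier runs and the new flask stem from a simulated flask for substances that don't exist; the scatter is artificial.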